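**Retrosynthetic overview**
- Feature: in each chromen-4-one unit the two fusion carbons of ring A are neighbours, C8a bearing O1 and C4a bearing the C4 carbonyl. C4a lies next to the oxygenated C5, so the C4a/C8a pair is read as an aryne polarised by the C5 oxygen, and it occurs twice across the C8–C8'' bond.
- Last disconnection: the six O–CH3 bonds, leading back to the hexamethyl ether.
- Key disconnection: both rings C are cut at C8a–O1, C4a–C4 and O1–C2. This gives a biaryl bis(ortho-silylaryl triflate) and two molecules of 3-(4-methoxyphenyl)propiolic acid, each of which supplies O1, C4, C3, C2 and ring B.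
- The bis(silyl triflate) comes from triflation, carbamate cleavage and twofold carbamate-directed silylation of a biaryl bis-carbamate. That biaryl is made by Ullmann coupling of the ortho-iodinated diethylcarbamate of 3,5-dimethoxyphenol.
- Ring order: rings A and B are purchased, the C8–C8'' bond is made first, and the two rings C are closed last in one flask.

Key step: step 7

Assumption: the target SMILES carries no descriptor for the C8–C8'' axis, so the compound is made as the racemic mixture of atropisomers.

Numbering note: flavone numbering is used for the chromenone units. In the biphenyls 6–11, biphenyl C1 = flavone C8, C2 = C8a, C3 = C4a, C4 = C5, C5 = C6 and C6 = C7.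

**Step 1**
Reactants: 1 3,5-dimethoxyphenol; 2 N,N-diethylcarbamoyl chloride
Product: 3 3,5-dimethoxyphenyl N,N-diethylcarbamate
Conditions: K2CO3, MeCN, reflux
Reagents that add atoms: N,N-diethylcarbamoyl chloride (2), CCN(CC)C(=O)Cl
Why: O-carbamoylation of a phenoxide with a carbamoyl chloride is routine and installs the strongest oxygen-based directing group for the two later metalations.

**Step 2**
Reactants: 3 3,5-dimethoxyphenyl N,N-diethylcarbamate
Product: 5 2-iodo-3,5-dimethoxyphenyl N,N-diethylcarbamate, via aryllithium 4 (not isolated)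
Conditions: s-BuLi, TMEDA, THF, −78 °C; then I2, THF, −78 °C → rt
Reagents that add atoms: iodine, II; sec-butyllithium, [Li]C(C)CC (lithium of 4 only)
Why: Directed ortho metalation, in which the carbamate and the C3 methoxy group act together on the C2–H between them and should outcompete the C4–H flanked only by methoxy groups, while holding the anion at −78 °C until iodine is added suppresses the anionic ortho-Fries shift.

**Step 3**
Reactants: 5 2-iodo-3,5-dimethoxyphenyl N,N-diethylcarbamate (two molecules)
Product: 6 4,4',6,6'-tetramethoxybiphenyl-2,2'-diyl bis(N,N-diethylcarbamate) (racemic axis)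
Conditions: activated Cu powder (excess), DMF, reflux, Ar
Reagents that add atoms: none
Why: Classical Ullmann reductive homocoupling on zerovalent copper, a reaction type established for 2,6-dioxygenated iodoarenes and tetra-ortho-substituted biaryls, and the tertiary carbamate has no N–H to arylate and tolerates the heat.

**Step 4**
Reactants: 6 4,4',6,6'-tetramethoxybiphenyl-2,2'-diyl bis(N,N-diethylcarbamate)
Product: 8 4,4',6,6'-tetramethoxy-3,3'-bis(trimethylsilyl)biphenyl-2,2'-diyl bis(N,N-diethylcarbamate), via 3,3'-dilithio biaryl 7 (not isolated)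
Conditions: s-BuLi (2.6 equiv), TMEDA, THF, −78 °C; then Me3SiCl, −78 °C → rt
Reagents that add atoms: chlorotrimethylsilane, C[Si](C)(C)Cl; sec-butyllithium, [Li]C(C)CC (lithium of 7 only)
Why: Twofold directed ortho metalation as known for 2,2'-biaryl bis-carbamates, since on each ring the only free position ortho to the carbamate is C3, which the C4 methoxy group also activates, and the dianion is trapped by Me3SiCl.

**Step 5**
Reactants: 8 4,4',6,6'-tetramethoxy-3,3'-bis(trimethylsilyl)biphenyl-2,2'-diyl bis(N,N-diethylcarbamate)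
Product: 9 4,4',6,6'-tetramethoxy-3,3'-bis(trimethylsilyl)biphenyl-2,2'-diol
Conditions: LiAlH4, THF, reflux; aq. potassium sodium tartrate work-up
Reagents that add atoms: none
Why: Hydride reduction of an aryl N,N-dialkylcarbamate expels the phenoxide and carries the carbamoyl carbon on to the N-methylamine, which leaves aryl–SiMe3 and aryl methyl ethers untouched, and the non-acidic work-up guards the electron-rich aryl silane against protodesilylation.

**Step 6**
Reactants: 9 4,4',6,6'-tetramethoxy-3,3'-bis(trimethylsilyl)biphenyl-2,2'-diol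
Product: 11 4,4',6,6'-tetramethoxy-3,3'-bis(trimethylsilyl)biphenyl-2,2'-diyl bis(trifluoromethanesulfonate), via dilithium bis-phenoxide 10 (not isolated)
Conditions: n-BuLi (2.1 equiv), Et2O, −78 → 0 °C; then Tf2O, −78 → 0 °C
Reagents that add atoms: trifluoromethanesulfonic anhydride, O=S(=O)(OS(=O)(=O)C(F)(F)F)C(F)(F)F; n-butyllithium, [Li]CCCC (lithium of 10 only)
Why: O-sulfonylation of a preformed lithium phenoxide with Tf2O is the standard way to triflate hindered ortho-silylphenols, and the absence of free acid avoids protodesilylation.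

**Step 7**
Reactants: 11 4,4',6,6'-tetramethoxy-3,3'-bis(trimethylsilyl)biphenyl-2,2'-diyl bis(trifluoromethanesulfonate); 12 3-(4-methoxyphenyl)propiolic acid (two molecules enter the product)
Product: 19 cupressuflavone hexamethyl ether, via caesium carboxylate 13 (not isolated), via mono-aryne 14 (not isolated), via ynone phenoxide 15 (not isolated), via mono-flavone silyl triflate 16 (not isolated), via flavone aryne 17 (not isolated), via flavone ynone phenoxide 18 (not isolated)
Conditions: 12 (3 equiv), CsF (8 equiv), THF, 125 °C, sealed tube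
Reagents that add atoms: 3-(4-methoxyphenyl)propiolic acid (12), COc1ccc(C#CC(=O)O)cc1; caesium fluoride, [Cs+].[F-] (caesium of 13, 15 and 18 only)
Why: Fluoride strips Me3Si from C4a and triflate leaves C8a, so each ring A becomes in its turn the C4a≡C8a aryne (14, 17); carboxylate 13 adds through oxygen to C8a, the C4a aryl anion closes on the ester carbonyl to a strained four-membered alkoxide, and rupture of its ring C–O bond gives the ortho-acyl phenoxide (15, 18) with C8a–O1 and C4a–C4 in place. The closest known reaction type is the CsF-mediated formal insertion of arynes into the C–O bond of carboxylic acids in hot THF, which gives ortho-hydroxyaryl ketones and with alkynoic acids runs on to chromones, so the step applies it twice to one new biaryl substrate. Each ring C closes by 6-endo-dig conjugate addition of the phenoxide O1 to the ynone carbon C2, the allenolate takes up on C3 the proton that 12 gave to fluoride, and the aprotic medium with a loose caesium ion pair favours this mode over 5-exo-dig closure to an aurone. No stereocentre is created, and the C8–C8'' axis, fixed since step 3, stays racemic. The site selectivity needed is oxygen attack at C8a and not at C4a: the σ-withdrawing C5 methoxy group distorts the aryne so that C8a is the more linear, more electrophilic carbon and the charge develops at C4a beside the methoxy group, the bias known from 3-methoxy- and 3,5-dimethoxybenzyne, and this electronic effect must outweigh the bulk of the C8 aryl group. The chemoselectivity needed is acyl transfer ahead of protonation of the C4a anion, which should be secured by the excess CsF (it keeps 12 as its salt, so little free acid is in solution), by the high temperature in THF and by the C8 aryl group pressing the acyloxy group toward C4a; the rings react independently, so the order 14 to 18 is only one of the possible sequences.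

**Step 8**
Reactants: 19 cupressuflavone hexamethyl ether
Product: 20 cupressuflavone
Conditions: BBr3 (excess), CH2Cl2, −78 °C → reflux; then H2O
Reagents that add atoms: none
Why: Lewis-acid ether cleavage in which BBr3 binds each aryl methyl ether and bromide removes the methyl group by SN2, the pyranones and the biaryl bond are inert, and avoiding hot protic acid excludes a Wessely–Moser ring opening and reclosure that would move the linkage from C8 to C6.

**Compound list**
1 | 3,5-dimethoxyphenol | COc1cc(O)cc(OC)c1 | starting material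
2 | N,N-diethylcarbamoyl chloride | CCN(CC)C(=O)Cl | starting material
3 | 3,5-dimethoxyphenyl N,N-diethylcarbamate | CCN(CC)C(=O)Oc1cc(OC)cc(OC)c1 | intermediate
4 | 2-lithio-3,5-dimethoxyphenyl N,N-diethylcarbamate | CCN(CC)C(=O)Oc1cc(OC)cc(OC)c1[Li] | intermediate (not isolated)
5 | 2-iodo-3,5-dimethoxyphenyl N,N-diethylcarbamate | CCN(CC)C(=O)Oc1cc(OC)cc(OC)c1I | intermediate
6 | 4,4',6,6'-tetramethoxybiphenyl-2,2'-diyl bis(N,N-diethylcarbamate) | CCN(CC)C(=O)Oc1cc(OC)cc(OC)c1-c1c(OC)cc(OC)cc1OC(=O)N(CC)CC | intermediate
7 | 3,3'-dilithio-4,4',6,6'-tetramethoxybiphenyl-2,2'-diyl bis(N,N-diethylcarbamate) | CCN(CC)C(=O)Oc1c([Li])c(OC)cc(OC)c1-c1c(OC)cc(OC)c([Li])c1OC(=O)N(CC)CC | intermediate (not isolated)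
8 | 4,4',6,6'-tetramethoxy-3,3'-bis(trimethylsilyl)biphenyl-2,2'-diyl bis(N,N-diethylcarbamate) | CCN(CC)C(=O)Oc1c([Si](C)(C)C)c(OC)cc(OC)c1-c1c(OC)cc(OC)c([Si](C)(C)C)c1OC(=O)N(CC)CC | intermediate
9 | 4,4',6,6'-tetramethoxy-3,3'-bis(trimethylsilyl)biphenyl-2,2'-diol | Oc1c([Si](C)(C)C)c(OC)cc(OC)c1-c1c(OC)cc(OC)c([Si](C)(C)C)c1O | intermediate
10 | dilithium 4,4',6,6'-tetramethoxy-3,3'-bis(trimethylsilyl)biphenyl-2,2'-diolate | [Li]Oc1c([Si](C)(C)C)c(OC)cc(OC)c1-c1c(OC)cc(OC)c([Si](C)(C)C)c1O[Li] | intermediate (not isolated)
11 | 4,4',6,6'-tetramethoxy-3,3'-bis(trimethylsilyl)biphenyl-2,2'-diyl bis(trifluoromethanesulfonate) | COc1cc(OC)c(-c2c(OC)cc(OC)c([Si](C)(C)C)c2OS(=O)(=O)C(F)(F)F)c(OS(=O)(=O)C(F)(F)F)c1[Si](C)(C)C | intermediate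
12 | 3-(4-methoxyphenyl)propiolic acid | COc1ccc(C#CC(=O)O)cc1 | starting material
13 | caesium 3-(4-methoxyphenyl)propiolate | [Cs+].[O-]C(=O)C#Cc1ccc(OC)cc1 | intermediate (not isolated)
14 | mono-aryne: one ring is the 3,5-dimethoxy-6-aryl-benzyne (C4a≡C8a), the other ring is still the silyl triflate | COC1=CC(OC)=C(C#C1)c2c(OC)cc(OC)c([Si](C)(C)C)c2OS(=O)(=O)C(F)(F)F | intermediate (not isolated)
15 | caesium phenoxide of the 2-hydroxy-3-[3-(4-methoxyphenyl)propioloyl]-4,6-dimethoxyphenyl ring, the other ring still the silyl triflate | [Cs+].[O-]c1c(C(=O)C#Cc2ccc(OC)cc2)c(OC)cc(OC)c1-c1c(OC)cc(OC)c([Si](C)(C)C)c1OS(=O)(=O)C(F)(F)F | intermediate (not isolated)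
16 | 2-[5,7-dimethoxy-2-(4-methoxyphenyl)-4-oxo-4H-chromen-8-yl]-3,5-dimethoxy-6-(trimethylsilyl)phenyl trifluoromethanesulfonate | O=c1cc(-c2ccc(OC)cc2)oc2c(-c3c(OC)cc(OC)c([Si](C)(C)C)c3OS(=O)(=O)C(F)(F)F)c(OC)cc(OC)c12 | intermediate (not isolated)
17 | 5,7-dimethoxy-2-(4-methoxyphenyl)chromen-4-one bearing at C8 the 3,5-dimethoxybenzyne ring (aryne carbon next to the biaryl bond) | O=c1cc(-c2ccc(OC)cc2)oc2c(C3=C(OC)C=C(OC)C#C3)c(OC)cc(OC)c12 | intermediate (not isolated)
18 | caesium phenoxide of 8-{2-hydroxy-4,6-dimethoxy-3-[3-(4-methoxyphenyl)propioloyl]phenyl}-5,7-dimethoxy-2-(4-methoxyphenyl)chromen-4-one | [Cs+].[O-]c1c(C(=O)C#Cc2ccc(OC)cc2)c(OC)cc(OC)c1-c1c(OC)cc(OC)c2c(=O)cc(-c3ccc(OC)cc3)oc12 | intermediate (not isolated)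
19 | cupressuflavone hexamethyl ether, 5,5',7,7'-tetramethoxy-2,2'-bis(4-methoxyphenyl)-4H,4'H-[8,8'-bichromene]-4,4'-dione | O=c1cc(-c2ccc(OC)cc2)oc2c(-c3c(OC)cc(OC)c4c(=O)cc(-c5ccc(OC)cc5)oc34)c(OC)cc(OC)c12 | intermediate
20 | cupressuflavone, 5,5',7,7'-tetrahydroxy-2,2'-bis(4-hydroxyphenyl)-4H,4'H-[8,8'-bichromene]-4,4'-dione | O=c1cc(-c2ccc(O)cc2)oc2c(-c3c(O)cc(O)c4c(=O)cc(-c5ccc(O)cc5)oc34)c(O)cc(O)c12 | target

**Step count**
Total step count: 8. Longest linear sequence: 8 (from 3,5-dimethoxyphenol).

**Steps most likely to fail**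

1. **Step 7.**
   - What may go wrong:
     - protonation of the C4a anion before it reaches the ester carbonyl, which gives plain O-arylation;
     - oxygen attack at C4a because C8a is crowded by the neighbouring ring;
     - capture of the aryne by a methoxy oxygen of the other ring;
     - thermal loss of CO2 from the alkynoic acid;
     - 5-exo instead of 6-endo closure.
   - Each of these errors counts twice, because both rings must succeed.
   - Fallback: the chalcone route without an aryne, setting out from 6 and coming back at 19. LiAlH4 in THF at reflux cleaves both carbamates of 6 to 4,4',6,6'-tetramethoxybiphenyl-2,2'-diol F1. Ac2O with BF3·OEt2 at about 85 °C then acetylates each ring ortho to the free hydroxyl (O-acetylation followed by a Fries shift held by the boron chelate), giving the 3,3'-diacetyl diol F2. Claisen–Schmidt condensation with 4-methoxybenzaldehyde (KOH, EtOH, rt) gives the (E,E)-bis-chalcone F3. Catalytic I2 in DMSO at 130 °C closes both rings by oxa-Michael addition and dehydrogenates them to 19.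

2. **Step 3.**
   - What may go wrong: hydrodeiodination on the copper surface and a sluggish coupling, because the iodide is electron-rich and flanked on both sides.
   - Fallback: a palladium cross-coupling of two different partners in place of the reductive homocoupling, setting out from 4 and 5 and coming back at 6. Aryllithium 4, generated from 3 as in step 2, is transmetalated with ZnCl2 in THF to [2-(diethylcarbamoyloxy)-4,6-dimethoxyphenyl]zinc chloride F4. This is joined to iodide 5 by Negishi coupling (Pd2(dba)3, RuPhos, THF, 70 °C; zerovalent palladium with a bulky biarylphosphine suited to tetra-ortho-substituted biaryls) to give 6.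

3. **Step 5.**
   - What may go wrong: incomplete hydride attack on carbamates shielded by SiMe3 on one side and the aryl group on the other, and loss of silicon from the electron-rich ring during reduction or work-up.
   - Fallback: silicon is introduced only after the phenols are free, by halogen–lithium exchange and silyl migration, setting out from 7 and coming back at 10.
     - Dianion 7, generated from 6 as in step 4, is quenched with 1,2-dibromo-1,1,2,2-tetrachloroethane to give the 3,3'-dibromo bis-carbamate F5.
     - NaOH in EtOH at reflux hydrolyses the carbamates, with no silicon at risk, to 3,3'-dibromo-4,4',6,6'-tetramethoxybiphenyl-2,2'-diol F6.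
     - (Me3Si)2NH at 80 °C gives the bis(trimethylsilyl ether) F7.
     - n-BuLi in THF at −78 °C performs the Br/Li exchange to the dilithio bis(silyl ether) F8, whose 1,3 O→C silyl shift (retro-Brook rearrangement) delivers the dilithium bis-phenoxide 10. This is triflated as in step 6.

**Further compounds**
F1 | step 7 | 4,4',6,6'-tetramethoxybiphenyl-2,2'-diol | Oc1cc(OC)cc(OC)c1-c1c(OC)cc(OC)cc1O
F2 | step 7 | 1,1'-(2,2'-dihydroxy-4,4',6,6'-tetramethoxybiphenyl-3,3'-diyl)diethanone | CC(=O)c1c(O)c(-c2c(O)c(C(C)=O)c(OC)cc2OC)c(OC)cc1OC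
F3 | step 7 | (2E,2'E)-1,1'-(2,2'-dihydroxy-4,4',6,6'-tetramethoxybiphenyl-3,3'-diyl)bis[3-(4-methoxyphenyl)prop-2-en-1-one] | COc1ccc(/C=C/C(=O)c2c(O)c(-c3c(O)c(C(=O)/C=C/c4ccc(OC)cc4)c(OC)cc3OC)c(OC)cc2OC)cc1
F4 | step 3 | [2-(diethylcarbamoyloxy)-4,6-dimethoxyphenyl]zinc chloride | CCN(CC)C(=O)Oc1cc(OC)cc(OC)c1[Zn]Cl
F5 | step 5 | 3,3'-dibromo-4,4',6,6'-tetramethoxybiphenyl-2,2'-diyl bis(N,N-diethylcarbamate) | CCN(CC)C(=O)Oc1c(Br)c(OC)cc(OC)c1-c1c(OC)cc(OC)c(Br)c1OC(=O)N(CC)CC
F6 | step 5 | 3,3'-dibromo-4,4',6,6'-tetramethoxybiphenyl-2,2'-diol | Oc1c(Br)c(OC)cc(OC)c1-c1c(OC)cc(OC)c(Br)c1O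
F7 | step 5 | 3,3'-dibromo-4,4',6,6'-tetramethoxy-2,2'-bis(trimethylsilyloxy)biphenyl | C[Si](C)(C)Oc1c(Br)c(OC)cc(OC)c1-c1c(OC)cc(OC)c(Br)c1O[Si](C)(C)C
F8 | step 5 | 3,3'-dilithio-4,4',6,6'-tetramethoxy-2,2'-bis(trimethylsilyloxy)biphenyl | C[Si](C)(C)Oc1c([Li])c(OC)cc(OC)c1-c1c(OC)cc(OC)c([Li])c1O[Si](C)(C)C
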